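The α-methyl-γ-butyrolactone (ring atoms O1, C2, C3, C4, C5) is disconnected at C3–C4. A 5-exo-trig radical cyclization of an open-chain β-iodoalkyl mixed acetal of acrolein joins the former iodomethyl carbon (C4) to the internal vinyl carbon (C3), converts the vinyl terminus into the C3 methyl and sets C3 trans to the resident C5 stereocentre, which stems from (R)-epichlorohydrin. The acetal carbon is the lactone carbonyl C2 at a lower oxidation level and is oxidised afterwards. The feature exploited is the 1,3-relation of the C3 methyl and the oxygen-bearing C5 across the C4 methylene. Sharpless epoxidation and Mitsunobu etherification with 7-hydroxy-8-methoxycoumarin complete the route.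

Key step: step 6

Assumption: 7-hydroxy-8-methoxycoumarin, (R)-epichlorohydrin and methoxyallene are taken as purchasable; the acetal carbon of 9 to 13 is carried as a mixture of epimers because it later becomes the lactone carbonyl.

Step 1
Reactants: 1 (R)-epichlorohydrin; 2 acetylene
Product: 4 (2R)-1-chloropent-4-yn-2-ol, via lithium acetylide 3 (not isolated)
Conditions: 2 (excess), n-BuLi, THF, −78 °C; BF3·OEt2; then 1, −78 °C; aq NH4Cl
Reagents that add atoms: none
Why: BF3-promoted alkynylation of the epoxide by lithium acetylide at the unsubstituted ring carbon leaves the C–O bond of the stereocentre untouched, so the (R) configuration of 1 should pass into 4 and the chloromethyl group is kept as the later radical site.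

Step 2
Reactants: 4 (2R)-1-chloropent-4-yn-2-ol
Product: 6 (2E,5R)-6-chloro-3-methylhex-2-ene-1,5-diol, via alkenylalane 5 (not isolated)
Conditions: Me3Al (3 equiv), Cp2ZrCl2 (0.25 equiv), CH2Cl2, 0 °C to rt; then (CH2O)n, THF, 0 °C to rt; aq Rochelle salt
Reagents that add atoms: trimethylaluminium, C[Al](C)C; paraformaldehyde (reacts as formaldehyde), C=O
Why: Negishi carboalumination adds methyl and aluminium syn across the terminal alkyne with methyl on the internal carbon, and hydroxymethylation of the alkenylalane with retention should fix the E trisubstituted allylic alcohol while the secondary hydroxyl rides along as its aluminium alkoxide.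

Step 3
Reactants: 6 (2E,5R)-6-chloro-3-methylhex-2-ene-1,5-diol
Product: 7 (2R,4E)-6-[(tert-butyldiphenylsilyl)oxy]-1-chloro-4-methylhex-4-en-2-ol
Conditions: TBDPSCl (1.05 equiv), imidazole, CH2Cl2, 0 °C
Reagents that add atoms: tert-butyl(chloro)diphenylsilane, CC(C)(C)[Si](Cl)(c1ccccc1)c1ccccc1
Why: Selective silylation should take the unhindered primary allylic hydroxyl and leave the secondary hydroxyl, which is flanked by the chloromethyl group, free for acetal formation.

Step 4
Reactants: 7 (2R,4E)-6-[(tert-butyldiphenylsilyl)oxy]-1-chloro-4-methylhex-4-en-2-ol; 8 methoxyallene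
Product: 9 tert-butyl{[(2E,5R)-6-chloro-5-[(1-methoxyprop-2-en-1-yl)oxy]-3-methylhex-2-en-1-yl]oxy}diphenylsilane
Conditions: 8 (2 equiv), Pd(OAc)2 (5 mol %), dppp (7.5 mol %), Et3N, MeCN, rt
Reagents that add atoms: none
Why: Palladium-catalysed hydroalkoxylation of the alkoxyallene (alkoxy-substituted π-allyl palladium attacked by the alcohol at the oxygen-bearing terminus) should give the mixed acetal of acrolein under non-acidic conditions; the new acetal centre forms without control, which does not matter.

Step 5
Reactants: 9 tert-butyl{[(2E,5R)-6-chloro-5-[(1-methoxyprop-2-en-1-yl)oxy]-3-methylhex-2-en-1-yl]oxy}diphenylsilane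
Product: 10 tert-butyl{[(2E,5R)-6-iodo-5-[(1-methoxyprop-2-en-1-yl)oxy]-3-methylhex-2-en-1-yl]oxy}diphenylsilane
Conditions: NaI (10 equiv), NaHCO3, 2-butanone, reflux, dark
Reagents that add atoms: sodium iodide, [Na+].[I-]
Why: Finkelstein exchange at the primary carbon should turn the sluggish chloride into an iodide that enters a radical chain at low temperature, with hydrogen carbonate keeping the acid-sensitive acetal intact.

Step 6
Reactants: 10 tert-butyl{[(2E,5R)-6-iodo-5-[(1-methoxyprop-2-en-1-yl)oxy]-3-methylhex-2-en-1-yl]oxy}diphenylsilane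
Product: 13 tert-butyl{[(2E)-4-[(2S,4R)-5-methoxy-4-methyloxolan-2-yl]-3-methylbut-2-en-1-yl]oxy}diphenylsilane, via primary alkyl radical 11 (not isolated), via oxolanylmethyl radical 12 (not isolated)
Conditions: Bu3SnH (1.2 equiv, syringe pump), Et3B (0.2 equiv), air, toluene (0.01 M), −20 °C
Reagents that add atoms: none
Why: Et3B/O2 starts a tin hydride chain in which Bu3Sn• abstracts iodine from 10, the primary radical 11 adds to the internal carbon of the acetal vinyl group and the exocyclic primary radical 12 takes hydrogen from Bu3SnH, so the C3–C4 bond, the oxolane ring and the C3 methyl arise together. The closest known reaction type is the tin hydride 5-exo-trig cyclization of β-haloalkyl allyl ethers (3-oxa-5-hexenyl radicals), the regiochemical reverse of the Ueno–Stork haloacetal cyclization. The ring closes in the 5-exo-trig mode, which for an oxygen-containing hexenyl chain should be much faster than 6-endo attack at the vinyl terminus. The new stereocentre C3 is controlled by the resident C5 centre through the chair-like transition state of hexenyl radical closures, in which the C5 side chain sits pseudo-equatorial and the methyl-bearing carbon ends up trans to it; the acetal methoxy group can sit equatorial in one epimer and anomerically favoured axial in the other without forcing the side chain axial. The step needs ring closure before hydrogen transfer and trans over cis selectivity, which the fast oxa-hexenyl closure, high dilution with slow tin hydride addition and the low temperature made possible by the iodide are meant to secure. The trisubstituted alkene can only be reached by 4-exo or 5-endo attack and the silyl ether is inert, so neither should interfere.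

Step 7
Reactants: 13 tert-butyl{[(2E)-4-[(2S,4R)-5-methoxy-4-methyloxolan-2-yl]-3-methylbut-2-en-1-yl]oxy}diphenylsilane
Product: 14 (3R,5S)-5-[(2E)-4-[(tert-butyldiphenylsilyl)oxy]-2-methylbut-2-en-1-yl]-3-methyloxolan-2-one
Conditions: CrO3, H2SO4, H2O, acetone, 0 °C
Reagents that add atoms: water, O
Why: Jones oxidation hydrolyses the cyclic methyl acetal to the lactol and oxidises it in the same flask, so both acetal epimers should converge on one lactone with C3 and C5 untouched, and the minor 3,5-cis lactone expected from step 6 is removed here by chromatography.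

Step 8
Reactants: 14 (3R,5S)-5-[(2E)-4-[(tert-butyldiphenylsilyl)oxy]-2-methylbut-2-en-1-yl]-3-methyloxolan-2-one
Product: 15 (3R,5S)-5-[(2E)-4-hydroxy-2-methylbut-2-en-1-yl]-3-methyloxolan-2-one
Conditions: TBAF, AcOH (1:1), THF, 0 °C to rt
Reagents that add atoms: none
Why: Fluoride desilylation buffered with acetic acid should free the allylic alcohol without opening the lactone or epimerising its α-carbon.

Step 9
Reactants: 15 (3R,5S)-5-[(2E)-4-hydroxy-2-methylbut-2-en-1-yl]-3-methyloxolan-2-one
Product: 16 (3R,5S)-5-{[(2R,3R)-3-(hydroxymethyl)-2-methyloxiran-2-yl]methyl}-3-methyloxolan-2-one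
Conditions: Ti(OiPr)4 (10 mol %), D-(−)-diethyl tartrate (12 mol %), t-BuOOH, 4 Å MS, CH2Cl2, −20 °C
Reagents that add atoms: tert-butyl hydroperoxide, CC(C)(C)OO
Why: Sharpless asymmetric epoxidation with the D-(−)-tartrate delivers oxygen to the alkene face that gives the (2R,3R) epoxy alcohol from a geraniol-type E allylic alcohol, under reagent control that should override the remote lactone centres, and the E geometry sets the trans relation of the two epoxide substituents.

Step 10
Reactants: 16 (3R,5S)-5-{[(2R,3R)-3-(hydroxymethyl)-2-methyloxiran-2-yl]methyl}-3-methyloxolan-2-one; 17 7-hydroxy-8-methoxycoumarin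
Product: 18 8-methoxy-7-{[(2R,3R)-3-methyl-3-{[(2S,4R)-4-methyl-5-oxooxolan-2-yl]methyl}oxiran-2-yl]methoxy}-2H-chromen-2-one
Conditions: PPh3, DIAD, THF, 0 °C to rt
Reagents that add atoms: none
Why: Mitsunobu etherification should let the acidic 7-hydroxyl displace the activated primary oxygen at the CH2 carbon by SN2, which touches neither epoxide stereocentre nor the lactone.

Compound list
1 | (R)-epichlorohydrin, (2R)-2-(chloromethyl)oxirane | ClC[C@H]1CO1 | starting material
2 | acetylene | C#C | starting material
3 | lithium acetylide, formed in the flask | [Li]C#C | intermediate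
4 | (2R)-1-chloropent-4-yn-2-ol | C#CC[C@@H](O)CCl | intermediate
5 | [(1E,4R)-5-chloro-4-(dimethylalumanyloxy)-2-methylpent-1-en-1-yl]dimethylalumane, formed in the flask | C[Al](C)/C=C(C)/C[C@@H](O[Al](C)C)CCl | intermediate
6 | (2E,5R)-6-chloro-3-methylhex-2-ene-1,5-diol | OC/C=C(C)/C[C@@H](O)CCl | intermediate
7 | (2R,4E)-6-[(tert-butyldiphenylsilyl)oxy]-1-chloro-4-methylhex-4-en-2-ol | CC(C)(C)[Si](OC/C=C(C)/C[C@@H](O)CCl)(c1ccccc1)c1ccccc1 | intermediate
8 | methoxyallene, 1-methoxypropa-1,2-diene | COC=C=C | starting material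
9 | tert-butyl{[(2E,5R)-6-chloro-5-[(1-methoxyprop-2-en-1-yl)oxy]-3-methylhex-2-en-1-yl]oxy}diphenylsilane, both epimers at the acetal carbon | CC(C)(C)[Si](OC/C=C(C)/C[C@@H](OC(OC)C=C)CCl)(c1ccccc1)c1ccccc1 | intermediate
10 | tert-butyl{[(2E,5R)-6-iodo-5-[(1-methoxyprop-2-en-1-yl)oxy]-3-methylhex-2-en-1-yl]oxy}diphenylsilane, both epimers at the acetal carbon | CC(C)(C)[Si](OC/C=C(C)/C[C@@H](OC(OC)C=C)CI)(c1ccccc1)c1ccccc1 | intermediate
11 | primary alkyl radical at the former iodomethyl carbon of 10, formed in the flask | CC(C)(C)[Si](OC/C=C(C)/C[C@@H](OC(OC)C=C)[CH2])(c1ccccc1)c1ccccc1 | intermediate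
12 | (oxolan-3-yl)methyl radical after 5-exo closure, formed in the flask | CC(C)(C)[Si](OC/C=C(C)/C[C@@H]1C[C@@H]([CH2])C(OC)O1)(c1ccccc1)c1ccccc1 | intermediate
13 | tert-butyl{[(2E)-4-[(2S,4R)-5-methoxy-4-methyloxolan-2-yl]-3-methylbut-2-en-1-yl]oxy}diphenylsilane, both epimers at the acetal carbon | CC(C)(C)[Si](OC/C=C(C)/C[C@@H]1C[C@@H](C)C(OC)O1)(c1ccccc1)c1ccccc1 | intermediate
14 | (3R,5S)-5-[(2E)-4-[(tert-butyldiphenylsilyl)oxy]-2-methylbut-2-en-1-yl]-3-methyloxolan-2-one | CC(C)(C)[Si](OC/C=C(C)/C[C@@H]1C[C@@H](C)C(=O)O1)(c1ccccc1)c1ccccc1 | intermediate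
15 | (3R,5S)-5-[(2E)-4-hydroxy-2-methylbut-2-en-1-yl]-3-methyloxolan-2-one | OC/C=C(C)/C[C@@H]1C[C@@H](C)C(=O)O1 | intermediate
16 | (3R,5S)-5-{[(2R,3R)-3-(hydroxymethyl)-2-methyloxiran-2-yl]methyl}-3-methyloxolan-2-one | OC[C@H]1O[C@]1(C)C[C@@H]1C[C@@H](C)C(=O)O1 | intermediate
17 | 7-hydroxy-8-methoxycoumarin (hydrangetin) | COc1c(O)ccc2ccc(=O)oc12 | starting material
18 | 8-methoxy-7-{[(2R,3R)-3-methyl-3-{[(2S,4R)-4-methyl-5-oxooxolan-2-yl]methyl}oxiran-2-yl]methoxy}-2H-chromen-2-one | COc1c(OC[C@H]2O[C@]2(C)C[C@@H]2C[C@@H](C)C(=O)O2)ccc2ccc(=O)oc12 | target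

Total step count: 10. Longest linear sequence: 10 steps (1 to 18).

Steps most likely to fail

Step 6. The trans selectivity may erode if one acetal epimer closes through a boat-like or axial-side-chain transition state, and hydrogen transfer to radical 11 may compete with ring closure. The fallback closes the same C3–C4 bond by metathesis and brings in the methyl group by enolate alkylation. It sets out from 7 and returns at 14. K2CO3 in MeOH closes the chlorohydrin to tert-butyl{[(2E)-3-methyl-4-[(2R)-oxiran-2-yl]but-2-en-1-yl]oxy}diphenylsilane F1. Trimethylsulfonium iodide and n-BuLi (THF, −10 °C to rt) open the epoxide at its terminal carbon and give the vinyl carbinol (3R,5E)-7-[(tert-butyldiphenylsilyl)oxy]-5-methylhepta-1,5-dien-3-ol F2. Acryloyl chloride and Et3N give (3R,5E)-7-[(tert-butyldiphenylsilyl)oxy]-5-methylhepta-1,5-dien-3-yl prop-2-enoate F3. Ring-closing metathesis with the second-generation Grubbs catalyst RuCl2(=CHPh)(H2IMes)(PCy3) in CH2Cl2 at reflux should form the butenolide (5R)-5-[(2E)-4-[(tert-butyldiphenylsilyl)oxy]-2-methylbut-2-en-1-yl]furan-2(5H)-one F4; the trisubstituted alkene is far less reactive than the vinyl group. Conjugate reduction with LiBH(s-Bu)3 at −78 °C and trapping of the lactone enolate with MeI on the face anti to the C5 substituent should then give 14.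

Step 2. The alkenylalane may be protonated before it captures formaldehyde, and the aluminium alkoxide may close onto the chloromethyl group. The fallback sets out from 4 and returns at 6. Alkenylalane 5 is trapped with ethyl chloroformate, a more reactive electrophile, to give ethyl (2E,5R)-6-chloro-5-hydroxy-3-methylhex-2-enoate F5. DIBAL-H (CH2Cl2, −78 °C) then reduces the ester to diol 6.

Step 1. Monolithium acetylide may disproportionate to the dilithium salt, and opening of the epoxide may stay incomplete. The fallback sets out from 1 and returns at 4. Lithium (trimethylsilyl)acetylide with BF3·OEt2 (THF, −78 °C) opens 1 to (2R)-1-chloro-5-(trimethylsilyl)pent-4-yn-2-ol F6. TBAF buffered with AcOH then removes the silyl group to give 4.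

Further compounds
F1 | step 6 | tert-butyl{[(2E)-3-methyl-4-[(2R)-oxiran-2-yl]but-2-en-1-yl]oxy}diphenylsilane | CC(C)(C)[Si](OC/C=C(C)/C[C@@H]1CO1)(c1ccccc1)c1ccccc1
F2 | step 6 | (3R,5E)-7-[(tert-butyldiphenylsilyl)oxy]-5-methylhepta-1,5-dien-3-ol | CC(C)(C)[Si](OC/C=C(C)/C[C@@H](O)C=C)(c1ccccc1)c1ccccc1
F3 | step 6 | (3R,5E)-7-[(tert-butyldiphenylsilyl)oxy]-5-methylhepta-1,5-dien-3-yl prop-2-enoate | CC(C)(C)[Si](OC/C=C(C)/C[C@@H](OC(=O)C=C)C=C)(c1ccccc1)c1ccccc1
F4 | step 6 | (5R)-5-[(2E)-4-[(tert-butyldiphenylsilyl)oxy]-2-methylbut-2-en-1-yl]furan-2(5H)-one | CC(C)(C)[Si](OC/C=C(C)/C[C@@H]1C=CC(=O)O1)(c1ccccc1)c1ccccc1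
F5 | step 2 | ethyl (2E,5R)-6-chloro-5-hydroxy-3-methylhex-2-enoate | CCOC(=O)/C=C(C)/C[C@@H](O)CCl
F6 | step 1 | (2R)-1-chloro-5-(trimethylsilyl)pent-4-yn-2-ol | C[Si](C)(C)C#CC[C@@H](O)CCl
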